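The eleven-membered keto-lactam ring contains a β-acyloxy ketone: ketone carbon C9, ethyl-bearing C10 and C11, the O–CH of the fused lactone D. This 1,3-pattern is the retron of a 2-isoxazoline, so the ring is closed by an intramolecular nitrile oxide–alkene cycloaddition. The nitrile oxide carbon (C9, terminus of the N-pentyl chain) bonds to C10 and its oxygen to C11 of a (Z)-but-1-enyl group on C12; one operation closes the ring, places both oxygens and sets C10 and C11 from alkene geometry and the C12 centre. The precursor is a 3-hydroxypyrrolidin-2-one (ring B) bearing lactone E, the (Z)-alkene, a methyl ester and an aldoxime.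

Key step: step 14

Remark on atom labels: N4 is the lactam nitrogen; C5–C8 are the four CH2 groups from N4 to the ketone C9; C10 is the CH(Et); C11 is the O–CH of lactone D; C12 is the CH joining lactone D to C1; C13 and C14 are the CH(CH3) and C=O of lactone D; C1 is the carbinol carbon; C2 is the ring CH2; C3 is the N–CH; C9a is the lactam C=O; C18–C21 are the appended lactone E (C18 = O–CH, C20 = CH(CH3)). Ring B is N4/C9a/C1/C2/C3.

Assumption: the d-menthol-series acetal butenolide 5 is taken as a purchasable reagent; the l-menthol series would give the enantiomeric C12/C13 centres.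

Step 1
Reactants: 1 L-allylglycine
Product: 2 (S)-2-hydroxypent-4-enoic acid
Conditions: NaNO2, 1 M H2SO4, H2O, 0 °C → rt
Reagents that add atoms: water, O
Why: Nitrous acid deamination (diazotisation) of the α-amino acid passes through the α-lactone, so two inversions should return the hydroxy acid with retention; no new stereocentre is made.

Step 2
Reactants: 2 (S)-2-hydroxypent-4-enoic acid; 3 pivalaldehyde
Product: 4 (2S,5S)-2-tert-butyl-5-(prop-2-enyl)-1,3-dioxolan-4-one
Conditions: p-TsOH (cat.), H2SO4 (cat.), pentane, reflux, Dean–Stark trap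
Reagents that add atoms: none
Why: Acid-catalysed acetalisation with water removal should give the cis-2,5-disubstituted dioxolanone, whose acetal carbon stores the configuration of the carbinol carbon (self-regeneration of stereocentres).

Step 3
Reactants: 4 (2S,5S)-2-tert-butyl-5-(prop-2-enyl)-1,3-dioxolan-4-one; 5 (5S)-5-(d-menthyloxy)furan-2(5H)-one
Product: 8 Michael–methylation adduct, via lithium enolate 6 (not isolated), via adduct enolate 7 (not isolated)
Conditions: LiN(iPr)2, THF, −78 °C; then 5, −78 °C; then MeI, DMPU, −78 → −40 °C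
Reagents that add atoms: iodomethane, CI
Why: Tandem Michael addition–enolate alkylation: the dioxolanone enolate should add anti to its tert-butyl group (quaternary C1, overall retention) and anti to the menthyloxy group of the butenolide (C12), and the lactone enolate so formed should be methylated anti to the new C12 substituent (C13, trans).

Step 4
Reactants: 8 Michael–methylation adduct
Product: 9 aldehyde (allyl group cut to CH2CHO)
Conditions: O3, CH2Cl2/MeOH, −78 °C; then Me2S, −78 °C → rt
Reagents that add atoms: ozone, [O-][O+]=O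
Why: Ozonolysis with reductive work-up cleaves the only alkene to the C3 aldehyde and touches no stereocentre.

Step 5
Reactants: 9 aldehyde; 10 5-aminopentan-1-ol
Product: 12 hydroxy lactam (N,O-hemiaminal at C3), via imine 11 (not isolated)
Conditions: THF, rt → 50 °C; aqueous work-up
Reagents that add atoms: none
Why: Imine condensation followed by 5-exo N-acylation by the dioxolanone (an activated acylal ester) should expel pivalaldehyde, free the C1 hydroxyl and give an N-acyliminium ion that is hydrated by the water of condensation; the C3 epimer mixture is inconsequential because C3 becomes planar in step 7.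

Step 6
Reactants: 13 3-methylfuran-2(5H)-one
Product: 14 3-methyl-2-(triisopropylsilyloxy)furan
Conditions: iPr3SiOTf, Et3N, CH2Cl2, 0 °C
Reagents that add atoms: triisopropylsilyl triflate, CC(C)[Si](OS(=O)(=O)C(F)(F)F)(C(C)C)C(C)C
Why: Soft enolisation and O-silylation of the butenolide gives the aromatic 2-silyloxyfuran, a vinylogous silyl ketene acetal.

Step 7
Reactants: 12 hydroxy lactam; 14 3-methyl-2-(triisopropylsilyloxy)furan
Product: 15 butenolide adduct
Conditions: BF3·OEt2, CH2Cl2, −78 °C
Reagents that add atoms: none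
Why: Vinylogous Mannich reaction of the N-acyliminium ion: the furan should attack C3 on the face cis to the pseudoaxial C1 oxygen and trans to the bulky C1 carbon substituent (1,3-induction in the envelope cation), and the open transition state should give the syn (threo) C3/C18 relationship usual for silyloxyfurans and five-membered N-acyliminium ions.

Step 8
Reactants: 15 butenolide adduct
Product: 16 lactone E compound
Conditions: H2 (1 atm), Rh/Al2O3, EtOAc, rt
Reagents that add atoms: none
Why: Heterogeneous hydrogenation should deliver hydrogen to the butenolide face anti to the C18 pyrrolidinyl substituent, placing the C20 methyl cis to it.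

Step 9
Reactants: 16 lactone E compound
Product: 17 lactol
Conditions: 2 M HCl, dioxane, 50 °C
Reagents that add atoms: water, O
Why: Acid hydrolysis of the acyl acetal (pseudo-ester) releases the menthol auxiliary and leaves the γ-hydroxy lactone, the ring form of the C11 aldehyde and C14 acid; C12 and C13 are not involved.

Step 10
Reactants: 17 lactol; 18 propyltriphenylphosphonium bromide
Product: 19 (Z)-alkene acid
Conditions: KN(SiMe3)2 (excess), THF, −78 → 0 °C; citric acid work-up
Reagents that add atoms: none
Why: Wittig olefination with a non-stabilised ylide under salt-free conditions: base opens the lactol to the aldehyde carboxylate and kinetic cis-oxaphosphetane formation should give the (Z)-alkene.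

Step 11
Reactants: 19 (Z)-alkene acid
Product: 20 methyl ester
Conditions: Me3SiCHN2, PhMe/MeOH, 0 °C
Reagents that add atoms: trimethylsilyldiazomethane, C[Si](C)(C)C=[N+]=[N-]
Why: Diazoalkane esterification under neutral conditions masks the acid, which would otherwise add to the nitrile oxide or lactonise onto the C1 hydroxyl.

Step 12
Reactants: 20 methyl ester
Product: 21 aldehyde
Conditions: Dess–Martin periodinane, NaHCO3, CH2Cl2, 0 °C → rt
Reagents that add atoms: none
Why: Dess–Martin oxidation converts the primary alcohol into the C9 aldehyde and cannot oxidise the tertiary C1 alcohol.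

Step 13
Reactants: 21 aldehyde
Product: 22 aldoxime
Conditions: NH2OH·HCl, NaOAc, EtOH/H2O, rt
Reagents that add atoms: hydroxylamine hydrochloride, NO.Cl
Why: Oxime condensation at buffered pH is far faster at the aldehyde than hydroxylaminolysis of the ester or lactone.

Step 14
Reactants: 22 aldoxime
Product: 25 bridged isoxazoline, via hydroximoyl chloride 23 (not isolated), via nitrile oxide 24 (not isolated)
Conditions: NCS, pyridine (cat.), CHCl3, rt; then syringe-pump addition over 20 h to Et3N, PhMe, 80 °C, 1 mM final concentration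
Reagents that add atoms: none
Why: Intramolecular nitrile oxide–alkene cycloaddition (Huisgen 1,3-dipolar cycloaddition): chlorination of the aldoxime and slow dehydrochlorination keep nitrile oxide 24 at very low concentration, and its concerted suprafacial [3+2] addition to the (Z)-alkene forms the C9–C10 and O–C11 bonds. The closest known reaction type is the macrocyclising nitrile oxide cycloaddition that gives bridged isoxazolines when the tether is long. Two rings close at once: the eleven-membered ring (C9, C10, C11, C12, C1, C9a, N4, C5–C8) by C9–C10 bond formation with the alkene endocyclic to it, and the five-membered isoxazoline (C9, N, O, C11, C10) in a concerted [3+2] mode, the two sharing C9–C10–C11 as a bridged bicycle. C10 is set relative to C11 by the (Z)-geometry, and C11 is set by C12: allylic 1,3-strain with the cis-ethyl group holds H12 in the alkene plane, so C1 and C13 flank the two faces, and the dipole, tethered through C1–C9a–N4 and able to hydrogen-bond to the C1 hydroxyl, should reach the face on the C1 side. The step needs regioselectivity (carbon to C10, oxygen to C11), which the preference of the chain-bearing dipole carbon for the alkene terminus remote from quaternary C1 and the lower strain of an eleven- over a ten-membered ring should secure; it also needs cyclisation to outrun furoxan dimerisation, which high dilution and slow generation of the dipole should secure.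

Step 15
Reactants: 25 bridged isoxazoline
Product: 27 target CNP0221273.1, via hydroxy ketone ester 26 (not isolated)
Conditions: Raney Ni, H2 (1 atm), B(OH)3, MeOH/H2O (5:1), rt; then PPTS (cat.), PhMe, 50 °C
Reagents that add atoms: water, O
Why: Hydrogenolysis of the N–O bond over Raney nickel with boric acid should hydrolyse the β-hydroxy imine to the β-hydroxy ketone without epimerising C10, and acid-catalysed transesterification should then close lactone D through the secondary C11 hydroxyl in kinetic preference to the tertiary C1 hydroxyl; no stereocentre changes.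

Compound list
1 | L-allylglycine, (S)-2-aminopent-4-enoic acid | N[C@@H](CC=C)C(=O)O | starting material
2 | (S)-2-hydroxypent-4-enoic acid | O[C@@H](CC=C)C(=O)O | intermediate
3 | pivalaldehyde | CC(C)(C)C=O | starting material
4 | (2S,5S)-2-tert-butyl-5-(prop-2-enyl)-1,3-dioxolan-4-one (cis) | C=CC[C@@H]1O[C@H](C(C)(C)C)OC1=O | intermediate
5 | (5S)-5-[(1S,2R,5S)-menthyloxy]furan-2(5H)-one (d-menthyl acetal butenolide) | O=C1C=C[C@@H](O[C@H]2C[C@@H](C)CC[C@@H]2C(C)C)O1 | starting material
6 | lithium enolate of 4 | [Li]OC1=C(CC=C)O[C@H](C(C)(C)C)O1 | intermediate (not isolated)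
7 | lithium lactone enolate of the Michael adduct | O=C1O[C@@H](C(C)(C)C)O[C@]1(CC=C)[C@@H]2[C@@H](O[C@H]3C[C@@H](C)CC[C@@H]3C(C)C)OC(O[Li])=C2 | intermediate (not isolated)
8 | (2S,5R)-2-tert-butyl-5-[(2S,3R,4S)-2-(d-menthyloxy)-4-methyl-5-oxooxolan-3-yl]-5-(prop-2-enyl)-1,3-dioxolan-4-one | O=C1O[C@@H](C(C)(C)C)O[C@]1(CC=C)[C@@H]2[C@@H](O[C@H]3C[C@@H](C)CC[C@@H]3C(C)C)OC(=O)[C@H]2C | intermediate
9 | aldehyde: 8 with the allyl group cut to a 2-oxoethyl group | O=C1O[C@@H](C(C)(C)C)O[C@]1(CC=O)[C@@H]2[C@@H](O[C@H]3C[C@@H](C)CC[C@@H]3C(C)C)OC(=O)[C@H]2C | intermediate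
10 | 5-aminopentan-1-ol | NCCCCCO | starting material
11 | N-(5-hydroxypentyl)imine of 9 | O=C1O[C@@H](C(C)(C)C)O[C@]1(CC=NCCCCCO)[C@@H]2[C@@H](O[C@H]3C[C@@H](C)CC[C@@H]3C(C)C)OC(=O)[C@H]2C | intermediate (not isolated)
12 | (3R)-3,5-dihydroxy-1-(5-hydroxypentyl)-3-[(2S,3R,4S)-2-(d-menthyloxy)-4-methyl-5-oxooxolan-3-yl]pyrrolidin-2-one (C5 epimers) | OCCCCCN1C(=O)[C@@](O)(CC1O)[C@@H]2[C@@H](O[C@H]3C[C@@H](C)CC[C@@H]3C(C)C)OC(=O)[C@H]2C | intermediate
13 | 3-methylfuran-2(5H)-one | CC1=CCOC1=O | starting material
14 | 3-methyl-2-(triisopropylsilyloxy)furan | CC1=C(O[Si](C(C)C)(C(C)C)C(C)C)OC=C1 | intermediate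
15 | (3R,5S)-3-hydroxy-1-(5-hydroxypentyl)-3-[(2S,3R,4S)-2-(d-menthyloxy)-4-methyl-5-oxooxolan-3-yl]-5-[(2S)-4-methyl-5-oxo-2,5-dihydrofuran-2-yl]pyrrolidin-2-one | OCCCCCN1C(=O)[C@@](O)(C[C@H]1[C@@H]2C=C(C)C(=O)O2)[C@@H]3[C@@H](O[C@H]4C[C@@H](C)CC[C@@H]4C(C)C)OC(=O)[C@H]3C | intermediate
16 | 15 with the butenolide saturated to the (2S,4S)-4-methyl-5-oxooxolan-2-yl group (lactone E) | OCCCCCN1C(=O)[C@@](O)(C[C@H]1[C@@H]2C[C@H](C)C(=O)O2)[C@@H]3[C@@H](O[C@H]4C[C@@H](C)CC[C@@H]4C(C)C)OC(=O)[C@H]3C | intermediate
17 | lactol: 16 with the menthyloxy group replaced by OH (C11 anomers) | OCCCCCN1C(=O)[C@@](O)(C[C@H]1[C@@H]2C[C@H](C)C(=O)O2)[C@@H]3C(O)OC(=O)[C@H]3C | intermediate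
18 | propyltriphenylphosphonium bromide | CCC[P+](c1ccccc1)(c1ccccc1)c1ccccc1.[Br-] | starting material
19 | (2S,3R,4Z)-3-{(3R,5S)-3-hydroxy-1-(5-hydroxypentyl)-5-[(2S,4S)-4-methyl-5-oxooxolan-2-yl]-2-oxopyrrolidin-3-yl}-2-methylhept-4-enoic acid | OCCCCCN1C(=O)[C@@](O)(C[C@H]1[C@@H]2C[C@H](C)C(=O)O2)[C@H](/C=C\CC)[C@H](C)C(=O)O | intermediate
20 | methyl ester of 19 | OCCCCCN1C(=O)[C@@](O)(C[C@H]1[C@@H]2C[C@H](C)C(=O)O2)[C@H](/C=C\CC)[C@H](C)C(=O)OC | intermediate
21 | aldehyde: 20 with an N-(5-oxopentyl) chain | O=CCCCCN1C(=O)[C@@](O)(C[C@H]1[C@@H]2C[C@H](C)C(=O)O2)[C@H](/C=C\CC)[C@H](C)C(=O)OC | intermediate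
22 | aldoxime of 21 (E/Z mixture) | ON=CCCCCN1C(=O)[C@@](O)(C[C@H]1[C@@H]2C[C@H](C)C(=O)O2)[C@H](/C=C\CC)[C@H](C)C(=O)OC | intermediate
23 | hydroximoyl chloride of 22 | ON=C(Cl)CCCCN1C(=O)[C@@](O)(C[C@H]1[C@@H]2C[C@H](C)C(=O)O2)[C@H](/C=C\CC)[C@H](C)C(=O)OC | intermediate (not isolated)
24 | nitrile oxide derived from 23 | [O-][N+]#CCCCCN1C(=O)[C@@](O)(C[C@H]1[C@@H]2C[C@H](C)C(=O)O2)[C@H](/C=C\CC)[C@H](C)C(=O)OC | intermediate (not isolated)
25 | bridged 2-isoxazoline: C9=N–O–C11 spanning C9/C10/C11 of the eleven-membered lactam, C14 methyl ester, configurations as in 27 | CC[C@@H]1C2=NO[C@@H]1[C@H]([C@H](C)C(=O)OC)[C@]3(O)C[C@@H]([C@@H]4C[C@H](C)C(=O)O4)N(CCCC2)C3=O | intermediate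
26 | β-hydroxy ketone methyl ester (C9 ketone, free C11 hydroxyl) | CC[C@@H]1C(=O)CCCCN2C(=O)[C@@](O)(C[C@H]2[C@@H]2C[C@H](C)C(=O)O2)[C@H]([C@H]1O)[C@H](C)C(=O)OC | intermediate (not isolated)
27 | CNP0221273.1 | CC[C@@H]1C(=O)CCCCN2C(=O)[C@@](O)(C[C@H]2[C@@H]2C[C@H](C)C(=O)O2)[C@@H]2[C@H]1OC(=O)[C@H]2C | target

Total step count: 15. Longest linear sequence: 14 steps (1–5, 7–15); step 6 is a one-step side branch.

Steps most likely to fail

Step 14. The nitrile oxide may be consumed by dimerisation or isomerisation faster than the slow eleven-membered cycloaddition to an unactivated cis-alkene. Fallback, setting out from 20 and returning at 25: the dipole is changed to a silyl nitronate, which does not dimerise. Alcohol 20 is converted with I2, PPh3 and imidazole into the primary iodide F1. NaNO2 and phloroglucinol in DMSO then give the nitroalkane F2. Me3SiCl and Et3N in benzene at high dilution generate the silyl nitronate, whose intramolecular cycloaddition to the (Z)-alkene should give the N-(trimethylsilyloxy)isoxazolidine F3. Acid (p-TsOH, CH2Cl2) eliminates trimethylsilanol and gives isoxazoline 25.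

Step 3. Conjugate addition of the congested, fully substituted lithium enolate may stall or revert (retro-Michael), and proton transfer to the butenolide may compete. Fallback, setting out from 4 and returning at 8: a Lewis-acid Mukaiyama–Michael addition in two stages. Dioxolanone 4 is trapped (LiN(iPr)2, Me3SiCl) as the silyl ketene acetal F4. This adds to 5 under TiCl4 in CH2Cl2 at −78 °C, anti to the tert-butyl and menthyloxy groups, to give after work-up the des-methyl adduct F5. In F5 only the lactone α-position is enolisable, and methylation (LiN(iPr)2, MeI) anti to the C12 substituent gives 8.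

Step 5. The acyl transfer may stall at the imine or enamine stage, or the amine may be diverted by the liberated pivalaldehyde or open the acetal lactone. Fallback, setting out from 8 and returning at 12: the order of events is reversed. Alkene 8 is heated with 10 (2-hydroxypyridine catalysis, toluene) to open the dioxolanone to the hydroxy amide F6 while the allyl group is still inert. Ozonolysis (O3, then Me2S) then unveils the aldehyde, which closes onto the secondary amide N–H to give hydroxy lactam 12.

Further compounds
F1 | step 14 | primary iodide (20 with the CH2OH replaced by CH2I) | ICCCCCN1C(=O)[C@@](O)(C[C@H]1[C@@H]2C[C@H](C)C(=O)O2)[C@H](/C=C\CC)[C@H](C)C(=O)OC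
F2 | step 14 | nitroalkane (N-(5-nitropentyl) analogue of 20) | [O-][N+](=O)CCCCCN1C(=O)[C@@](O)(C[C@H]1[C@@H]2C[C@H](C)C(=O)O2)[C@H](/C=C\CC)[C@H](C)C(=O)OC
F3 | step 14 | N-(trimethylsilyloxy)isoxazolidine (C9 epimers) | CC[C@@H]1C2N(O[Si](C)(C)C)O[C@@H]1[C@H]([C@H](C)C(=O)OC)[C@]3(O)C[C@@H]([C@@H]4C[C@H](C)C(=O)O4)N(CCCC2)C3=O
F4 | step 3 | silyl ketene acetal of 4, (2S)-2-tert-butyl-5-(prop-2-enyl)-4-(trimethylsilyloxy)-1,3-dioxole | C=CCC1=C(O[Si](C)(C)C)O[C@@H](C(C)(C)C)O1
F5 | step 3 | des-methyl Michael adduct (8 without the C13 methyl) | O=C1O[C@@H](C(C)(C)C)O[C@]1(CC=C)[C@@H]2[C@@H](O[C@H]3C[C@@H](C)CC[C@@H]3C(C)C)OC(=O)C2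
F6 | step 5 | N-(5-hydroxypentyl) α-hydroxy amide with intact allyl group | OCCCCCNC(=O)[C@@](O)(CC=C)[C@@H]1[C@@H](O[C@H]2C[C@@H](C)CC[C@@H]2C(C)C)OC(=O)[C@H]1C
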